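**Plan**

- Target numbering: C1 (CH–aryl), C2 (CH–CH3), C3 (=C–CH3), C4 (=CH), C4a/C8a ring fusion, 6,8-OMe, 7-OH; the target is the cis-(1S,2S) isomer.
- Cuts: C3–CH3 (methyl coupling at a C3 enol triflate, i.e. C3=O); then C4 is taken out from between C4a and C3 (retro one-carbon ring expansion to a 1-indanone with a C4a–C3 bond); then C1–C8a (Nazarov) and C1–C2 (aldol), back to syringaldehyde and propiosyringone.
- Forward: the aldol joins the two aryl units, the five-membered ring closes, is flattened to the indenone and hydrogenated, then grows to the six-membered ring; the C3 methyl and the C3=C4 bond come last.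
- Enabling feature: in the indanone the carbonyl carbon (future C3) is bonded to aryl carbon C4a, which is para to the C7 oxygen. This donor-activated aryl carbon migrates, so the new CH (C4) enters only between C4a and C3, and the ketone ends β to the arene, where enolisation toward benzylic C4 fixes the C3=C4 position.
- Stereochemistry: both centres come from one catalyst-controlled syn addition of H2 to the planar tetrasubstituted C1=C2 bond of the indenone (cis by mechanism, absolute sense by the ligand). C1 is never enolisable; C2 is carried through a base-free ring expansion and a kinetic C4 enolisation.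

Key step: step 6

Remark: propiosyringone (2) is taken as a catalogue compound, and the ligand antipode that delivers the (2S,3S) series in step 5 is fixed in an initial screen.

**Step 1**
Reactants: 1 syringaldehyde; 2 propiosyringone
Product: 3 (E)-α-methylchalcone bisphenol
Conditions: HCl (g), EtOH/AcOH, 0 °C → rt
Reagents that add atoms: none
Why: Acid-catalysed Claisen–Schmidt aldol condensation; the enol of the ethyl ketone adds to the protonated aldehyde and dehydration should give the conjugated (E)-enone, acid being used because phenoxides would deactivate both partners under base.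

**Step 2**
Reactants: 3 (E)-α-methylchalcone bisphenol
Product: 4 racemic trans-indanone bisphenol
Conditions: TFA (neat), 80 °C, sealed tube
Reagents that add atoms: none
Why: Nazarov cyclisation of the O-protonated aryl vinyl ketone; the ring carbon ortho to the acyl group (ortho and para to OMe) closes onto the β-carbon cation stabilised by the second aryl group, and the two racemic centres formed are erased again in step 4.

**Step 3**
Reactants: 4 racemic trans-indanone bisphenol
Product: 5 racemic trans-indanone bis(TIPS) ether
Conditions: TIPSCl, imidazole, DMF, 40 °C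
Reagents that add atoms: triisopropylsilyl chloride, CC(C)[Si](Cl)(C(C)C)C(C)C
Why: Standard silylation of the two 2,6-dimethoxyphenols; the TIPS ethers should tolerate DDQ, hydrogenation, BF3 at low temperature, amide base and Grignard reagent, and leave under fluoride without touching the styrene.

**Step 4**
Reactants: 5 racemic trans-indanone bis(TIPS) ether
Product: 6 2-methyl-3-arylindenone bis(TIPS) ether
Conditions: DDQ, 1,4-dioxane, 90 °C
Reagents that add atoms: none
Why: Quinone dehydrogenation of a 3-arylindanone; hydride is abstracted from the doubly benzylic C3–H and loss of the C2 proton should give the planar tetrasubstituted enone.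

**Step 5**
Reactants: 6 2-methyl-3-arylindenone bis(TIPS) ether
Product: 7 cis-(2S,3S)-indanone bis(TIPS) ether
Conditions: H2 (60 bar), cationic Ru(II) hydride/Josiphos-type bisphosphine (2 mol%), CH2Cl2, 25 °C; product kept away from base
Reagents that add atoms: none
Why: Asymmetric hydrogenation of a tetrasubstituted cyclic enone C=C (the reaction type used for cis-2,3-disubstituted cyclopentanones); both hydrogens add to one face, so methyl and aryl must end cis, and the chiral ligand selects the face that gives (2S,3S).

**Step 6**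
Reactants: 7 cis-(2S,3S)-indanone bis(TIPS) ether
Product: 9 cis-(3S,4S)-2-tetralone bis(TIPS) ether, via α-trimethylsilyl ketone 8 (not isolated)
Conditions: TMSCHN2 (1.5 equiv), BF3·OEt2 (1.2 equiv), CH2Cl2, −78 → −30 °C; then 1 M HCl, THF, 0 °C
Reagents that add atoms: trimethylsilyldiazomethane, C[Si](C)(C)C=[N+]=[N-]
Why: The BF3-activated C1=O of 7 is attacked by the nucleophilic carbon of TMSCHN2 to give a β-oxido diazonium adduct; loss of N2 is coupled to a 1,2-shift of the ring bond C1–C7a, so the silyl-bearing carbon is inserted between the arene and the carbonyl (8), and acidic work-up replaces silicon by hydrogen. The closest known reaction type is the Lewis-acid-promoted diazoalkane homologation of 1-indanones and 1-tetralones to 2-tetralones and 2-benzosuberones (Tiffeneau–Demjanov-type ring expansion). No ring is closed by cyclisation: the existing five-membered ring is widened to the six-membered ring by insertion of one carbon. No stereocentre remains from the step (the C–Si centre of 8 is transient); C4 of 9 (old C3) is not enolisable, and C3 of 9 (old C2) should not be deprotonated under base-free Lewis-acidic conditions at low temperature, so the cis relation from step 5 should be carried over. The selectivity needed is migration of aryl carbon C7a and not of the secondary alkyl carbon C2; it should be secured by the para silyloxy donor on the migrating aryl carbon (phenonium-like transition state). The bulky C-silyl group of 8 should shield the new, more electrophilic ketone from a second homologation.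

**Step 7**
Reactants: 9 cis-(3S,4S)-2-tetralone bis(TIPS) ether
Product: 10 cis-(3S,4S)-dihydronaphthyl triflate bis(TIPS) ether
Conditions: KHMDS, THF, −78 °C (ketone added to the base); then PhNTf2, −78 → 0 °C
Reagents that add atoms: N-phenylbis(trifluoromethanesulfonimide), FC(F)(F)S(=O)(=O)N(c1ccccc1)S(=O)(=O)C(F)(F)F
Why: Kinetic enolisation of a 2-tetralone goes to the benzylic CH2 and not to the hindered tertiary C3–H, so O-triflation should fix the double bond at the future C3=C4 and remove the only pathway for epimerisation of the methyl-bearing centre.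

**Step 8**
Reactants: 10 cis-(3S,4S)-dihydronaphthyl triflate bis(TIPS) ether
Product: 11 target bis(TIPS) ether
Conditions: MeMgBr, Fe(acac)3 (5 mol%), THF/NMP, −30 → 0 °C
Reagents that add atoms: methylmagnesium bromide, C[Mg]Br
Why: Iron-catalysed Kumada-type coupling of an alkenyl triflate with a methyl Grignard reagent; it is fast at low temperature and does not touch the sp3 stereocentres or the aryl silyl ethers.

**Step 9**
Reactants: 11 target bis(TIPS) ether
Product: 12 CNP0141907.1
Conditions: TBAF, AcOH, THF, 0 °C, under argon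
Reagents that add atoms: none
Why: Fluoride cleavage of the aryl silyl ethers; buffering with acetic acid keeps the electron-rich phenoxides and the acid- and oxidation-sensitive 1,2-dihydronaphthalene intact.

**Compound list**

1 | syringaldehyde (4-hydroxy-3,5-dimethoxybenzaldehyde) | COc1cc(C=O)cc(OC)c1O | starting material
2 | propiosyringone (1-(4-hydroxy-3,5-dimethoxyphenyl)propan-1-one) | CCC(=O)c1cc(OC)c(O)c(OC)c1 | starting material
3 | (E)-1,3-bis(4-hydroxy-3,5-dimethoxyphenyl)-2-methylprop-2-en-1-one | COc1cc(/C=C(\C)C(=O)c2cc(OC)c(O)c(OC)c2)cc(OC)c1O | intermediate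
4 | racemic trans-5-hydroxy-3-(4-hydroxy-3,5-dimethoxyphenyl)-4,6-dimethoxy-2-methylindan-1-one (one enantiomer drawn, 2R,3S) | COc1cc([C@H]2c3c(cc(OC)c(O)c3OC)C(=O)[C@@H]2C)cc(OC)c1O | intermediate
5 | racemic trans-3-[3,5-dimethoxy-4-(triisopropylsilyloxy)phenyl]-4,6-dimethoxy-2-methyl-5-(triisopropylsilyloxy)indan-1-one (one enantiomer drawn) | COc1cc([C@H]2c3c(cc(OC)c(O[Si](C(C)C)(C(C)C)C(C)C)c3OC)C(=O)[C@@H]2C)cc(OC)c1O[Si](C(C)C)(C(C)C)C(C)C | intermediate
6 | 3-[3,5-dimethoxy-4-(triisopropylsilyloxy)phenyl]-4,6-dimethoxy-2-methyl-5-(triisopropylsilyloxy)-1H-inden-1-one | COc1cc(C2=C(C)C(=O)c3cc(OC)c(O[Si](C(C)C)(C(C)C)C(C)C)c(OC)c32)cc(OC)c1O[Si](C(C)C)(C(C)C)C(C)C | intermediate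
7 | (2S,3S)-3-[3,5-dimethoxy-4-(triisopropylsilyloxy)phenyl]-4,6-dimethoxy-2-methyl-5-(triisopropylsilyloxy)indan-1-one (cis) | COc1cc([C@H]2c3c(cc(OC)c(O[Si](C(C)C)(C(C)C)C(C)C)c3OC)C(=O)[C@H]2C)cc(OC)c1O[Si](C(C)C)(C(C)C)C(C)C | intermediate
8 | (3S,4S)-4-[3,5-dimethoxy-4-(triisopropylsilyloxy)phenyl]-5,7-dimethoxy-3-methyl-6-(triisopropylsilyloxy)-1-(trimethylsilyl)-3,4-dihydronaphthalen-2(1H)-one (both C1 epimers) | COc1cc([C@H]2c3c(cc(OC)c(O[Si](C(C)C)(C(C)C)C(C)C)c3OC)C([Si](C)(C)C)C(=O)[C@H]2C)cc(OC)c1O[Si](C(C)C)(C(C)C)C(C)C | intermediate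
9 | (3S,4S)-4-[3,5-dimethoxy-4-(triisopropylsilyloxy)phenyl]-5,7-dimethoxy-3-methyl-6-(triisopropylsilyloxy)-3,4-dihydronaphthalen-2(1H)-one | COc1cc([C@H]2c3c(cc(OC)c(O[Si](C(C)C)(C(C)C)C(C)C)c3OC)CC(=O)[C@H]2C)cc(OC)c1O[Si](C(C)C)(C(C)C)C(C)C | intermediate
10 | (3S,4S)-4-[3,5-dimethoxy-4-(triisopropylsilyloxy)phenyl]-5,7-dimethoxy-3-methyl-6-(triisopropylsilyloxy)-3,4-dihydronaphthalen-2-yl trifluoromethanesulfonate | COc1cc([C@H]2c3c(cc(OC)c(O[Si](C(C)C)(C(C)C)C(C)C)c3OC)C=C(OS(=O)(=O)C(F)(F)F)[C@H]2C)cc(OC)c1O[Si](C(C)C)(C(C)C)C(C)C | intermediate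
11 | (1S,2S)-1-[3,5-dimethoxy-4-(triisopropylsilyloxy)phenyl]-6,8-dimethoxy-2,3-dimethyl-7-(triisopropylsilyloxy)-1,2-dihydronaphthalene | COc1cc([C@H]2c3c(cc(OC)c(O[Si](C(C)C)(C(C)C)C(C)C)c3OC)C=C(C)[C@H]2C)cc(OC)c1O[Si](C(C)C)(C(C)C)C(C)C | intermediate
12 | CNP0141907.1, (7S,8S)-8-(4-hydroxy-3,5-dimethoxyphenyl)-1,3-dimethoxy-6,7-dimethyl-7,8-dihydronaphthalen-2-ol | COc1cc([C@H]2c3c(cc(OC)c(O)c3OC)C=C(C)[C@H]2C)cc(OC)c1O | target

**Step count**

Total steps: 9. Longest linear sequence: 9 steps (from 1 and 2 to 12).

**Steps most likely to fail**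

Step 5. Hydrogen delivery to the hindered tetrasubstituted double bond (flanked by a peri methoxy group and two bulky aryl silyl ethers) may be slow or poorly face-selective, or the carbonyl may be reduced in competition. The fallback sets out from 6 and separates the two stereo-defining events. A copper hydride conjugate reduction (Cu(OAc)2, DTBM-SEGPHOS, (EtO)2MeSiH, toluene, 0 °C) should set the aryl-bearing centre and give the (1R)-3-[diethoxy(methyl)silyloxy]-1-aryl-2-methyl-1H-indene F1 (same spatial arrangement as C3 of 7). Cold hydrolysis (dilute HCl, THF, −20 °C) should then protonate C2 kinetically from the face opposite the aryl group, placing the methyl cis and returning to 7.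

Step 6. The secondary alkyl carbon may migrate instead of the aryl carbon, the methyl-bearing centre may epimerise on the Lewis acid, or epoxide formation may compete. The fallback sets out from 7 and uses an oxidative 1,2-aryl shift in which only the aryl group can migrate. Base-free methylenation (Cp2TiMe2, toluene, 70 °C) should give the (2S,3S)-1-methylidene-indane F2. Hydroxy(tosyloxy)iodobenzene in methanol then adds iodine(III) to the CH2 terminus and methanol to the benzylic carbon, and the aryl group shifts with loss of iodobenzene to give the ring-expanded dimethyl ketal F3. Dilute aqueous acid hydrolyses F3 and comes back to the route at 9.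

Step 7. Proton exchange between the enolate and unreacted ketone, or partial deprotonation at the methyl-bearing carbon, may erode the cis configuration or give the regioisomeric triflate. The fallback sets out from 9 and avoids enolates. Addition of MeMgBr/CeCl3 (THF, −78 °C) should give the tertiary carbinol F4, and syn dehydration with methyl N-(triethylammoniumsulfonyl)carbamate (benzene, 50 °C) toward the benzylic C–H should give the conjugated alkene, coming back to the route at 11 without passing through 10.

**Further compounds**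

F1 | step 5 | (1R)-3-[diethoxy(methyl)silyloxy]-1-[3,5-dimethoxy-4-(triisopropylsilyloxy)phenyl]-5,7-dimethoxy-2-methyl-6-(triisopropylsilyloxy)-1H-indene | COc1cc([C@H]2c3c(cc(OC)c(O[Si](C(C)C)(C(C)C)C(C)C)c3OC)C(O[Si](C)(OCC)OCC)=C2C)cc(OC)c1O[Si](C(C)C)(C(C)C)C(C)C
F2 | step 6 | (2S,3S)-3-[3,5-dimethoxy-4-(triisopropylsilyloxy)phenyl]-4,6-dimethoxy-2-methyl-1-methylidene-5-(triisopropylsilyloxy)indane | COc1cc([C@H]2c3c(cc(OC)c(O[Si](C(C)C)(C(C)C)C(C)C)c3OC)C(=C)[C@H]2C)cc(OC)c1O[Si](C(C)C)(C(C)C)C(C)C
F3 | step 6 | (3S,4S)-4-[3,5-dimethoxy-4-(triisopropylsilyloxy)phenyl]-2,2,5,7-tetramethoxy-3-methyl-6-(triisopropylsilyloxy)-1,2,3,4-tetrahydronaphthalene | COc1cc([C@H]2c3c(cc(OC)c(O[Si](C(C)C)(C(C)C)C(C)C)c3OC)CC(OC)(OC)[C@H]2C)cc(OC)c1O[Si](C(C)C)(C(C)C)C(C)C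
F4 | step 7 | (3S,4S)-4-[3,5-dimethoxy-4-(triisopropylsilyloxy)phenyl]-5,7-dimethoxy-2,3-dimethyl-6-(triisopropylsilyloxy)-1,2,3,4-tetrahydronaphthalen-2-ol (both C2 epimers) | COc1cc([C@H]2c3c(cc(OC)c(O[Si](C(C)C)(C(C)C)C(C)C)c3OC)CC(C)(O)[C@H]2C)cc(OC)c1O[Si](C(C)C)(C(C)C)C(C)C
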